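**Plan**
1. Retrosynthesis first cuts the two butanoyl C–C bonds (ring A C1 and the one free carbon of ring B) and the two aryl O–methyl bonds, leaving a benzylated filicinic acid.
2. Ring A is a 2,2-dimethylcyclohexane-1,3,5-trione: C2, C4 and C6 are at carbonyl level around the quaternary C3, and C5 carries the bridge CH2. This is the ring form of a 4,4-dimethyl-3,5-dioxo ester, so the C5–C6 bond is cut next (intramolecular Claisen disconnection).
3. The open chain is then cut at the ester carbon (dimethyl carbonate) and at the bridge CH2–C5 bond (aldol of 3,3-dimethylpentane-2,4-dione with the ring B aldehyde made from 2,5-dimethylresorcinol).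
4. Forward: ring B is bought and capped, the chain is joined to it and extended by the ester carbon, ring A (the only ring made) is closed, both butanoyl groups are put on while the phenols are still methylated, and the ethers are cleaved last.
5. Stereochemistry: the target has no stereocentre; the racemic carbinol and the E alkene of the aldol stage are erased by elimination and hydrogenation.

Key step: step 6

Remark: the target is an enolised β-triketone drawn as one tautomer, and all ring A tautomers are treated as the same compound. Ring A locants C1–C6 are those used in the plan; systematic names use their own locants. The butanoyl-bearing carbon of ring B is position 5 of the 2,4-dioxygenated 3,6-dimethylphenyl group in those names.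

**Step 1**
Reactants: 1 2,5-dimethylresorcinol
Product: 2 1,3-dimethoxy-2,5-dimethylbenzene
Conditions: MeI (3 equiv), K2CO3 (3 equiv), acetone, reflux
Reagents that add atoms: iodomethane, CI
Why: Williamson ether synthesis, in which both phenoxides formed by K2CO3 are methylated by SN2 attack on MeI and O-alkylation should dominate over C-alkylation in acetone.

**Step 2**
Reactants: 2 1,3-dimethoxy-2,5-dimethylbenzene
Product: 4 2,4-dimethoxy-3,6-dimethylbenzaldehyde, via aryl iminium chloride 3 (not isolated)
Conditions: POCl3 (1.5 equiv), DMF, 0 °C to 70 °C; then ice-water, 50 °C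
Reagents that add atoms: N,N-dimethylformamide, CN(C)C=O (formyl carbon); water, O (carbonyl oxygen); phosphoryl chloride, O=P(Cl)(Cl)Cl (chloride of intermediate 3 only)
Why: Vilsmeier–Haack formylation, in which the chloroiminium ion attacks one of the two equivalent free positions (each ortho to one methoxy group and para to the other), so only one regioisomer can form, and the iminium salt deactivates the ring against a second attack before water releases the aldehyde.

**Step 3**
Reactants: 4 2,4-dimethoxy-3,6-dimethylbenzaldehyde; 5 3,3-dimethylpentane-2,4-dione
Product: 8 (E)-6-(2,4-dimethoxy-3,6-dimethylphenyl)-3,3-dimethylhex-5-ene-2,4-dione, via aldol adduct 6 (not isolated), via benzylic mesylate 7 (not isolated)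
Conditions: 5 (1.3 equiv), LiN(iPr)2 (1.3 equiv), THF, −78 °C; then 4, −78 °C; AcOH quench; crude 6, MsCl, Et3N, CH2Cl2, 0 °C to rt
Reagents that add atoms: methanesulfonyl chloride, CS(=O)(=O)Cl (its atoms remain only in intermediate 7)
Why: Directed aldol addition of the preformed lithium enolate of the symmetrical diketone to the non-enolisable aldehyde, followed by mesylation and E1cB elimination, should give the E enone without any hydroxide or alkoxide that could split the non-enolisable 1,3-diketone by retro-Claisen cleavage; the carbinol centre of 6 and 7 is racemic and is erased in the elimination.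

**Step 4**
Reactants: 8 (E)-6-(2,4-dimethoxy-3,6-dimethylphenyl)-3,3-dimethylhex-5-ene-2,4-dione
Product: 9 6-(2,4-dimethoxy-3,6-dimethylphenyl)-3,3-dimethylhexane-2,4-dione
Conditions: H2 (1 atm), Pd/C (10% Pd on carbon), EtOAc, rt
Reagents that add atoms: none
Why: Heterogeneous catalytic hydrogenation, in which Pd/C saturates the conjugated styrene-type C=C far faster than it touches the hindered dialkyl ketones or the aryl methyl ethers.

**Step 5**
Reactants: 9 6-(2,4-dimethoxy-3,6-dimethylphenyl)-3,3-dimethylhexane-2,4-dione; 10 dimethyl carbonate
Product: 11 methyl 7-(2,4-dimethoxy-3,6-dimethylphenyl)-4,4-dimethyl-3,5-dioxoheptanoate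
Conditions: NaH (2.5 equiv), (MeO)2CO (3 equiv), THF, reflux; then cold 1 M HCl
Reagents that add atoms: dimethyl carbonate (10), COC(=O)OC
Why: Crossed Claisen condensation (methoxycarbonylation) of a ketone enolate with dimethyl carbonate, which under equilibrating conditions should settle on the methyl group because only that product is drained off as the unhindered, doubly stabilised sodium enolate of a CH2 between ketone and ester, whereas acylation at the chain CH2 is hindered and reversible.

**Step 6**
Reactants: 11 methyl 7-(2,4-dimethoxy-3,6-dimethylphenyl)-4,4-dimethyl-3,5-dioxoheptanoate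
Product: 12 2-[(2,4-dimethoxy-3,6-dimethylphenyl)methyl]-3,5-dihydroxy-4,4-dimethylcyclohexa-2,5-dien-1-one (benzylated filicinic acid)
Conditions: KOtBu (3 equiv), THF, 0 °C to reflux; then 1 M HCl
Reagents that add atoms: none
Why: Intramolecular Claisen (Dieckmann) condensation: the first equivalent of KOtBu removes the acidic C2 proton of the β-keto ester, further base reversibly forms the enolate of the C5 ketone towards chain carbon C6, and C6 adds to the ester carbonyl C1 with loss of methoxide, which makes the ring A bond C5–C6. The closest known reaction type is the base-induced cyclisation of 4,4-dialkyl-3,5-dioxo esters to 2,2-dialkylcyclohexane-1,3,5-triones, as used for filicinic and syncarpic acids. Ring A closes in a 6-(enolendo)-exo-trig mode, the enolate C=C lying inside the new ring and the ester C=O outside it. No stereocentre is created, because the product is a fully enolisable, achiral trione. The step needs C-acylation by C6 to win over O-acylation and over retro-Claisen fragmentation of the non-enolisable 1,3-diketone: the gem-dimethyl carbon folds the chain (gem-dialkyl effect), the C2 enolate shields the C3 carbonyl while cleavage at C5 would have to expel an unfavourable dianion, the base is the poorly nucleophilic tert-butoxide, any enol lactone from O-attack reopens under the alkoxide conditions, and only the carbocyclic trione is removed irreversibly as its delocalised potassium salt.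

**Step 7**
Reactants: 12 2-[(2,4-dimethoxy-3,6-dimethylphenyl)methyl]-3,5-dihydroxy-4,4-dimethylcyclohexa-2,5-dien-1-one; 13 butyric anhydride
Product: 14 2-butanoyl-6-[(5-butanoyl-2,4-dimethoxy-3,6-dimethylphenyl)methyl]-3,5-dihydroxy-4,4-dimethylcyclohexa-2,5-dien-1-one
Conditions: (PrCO)2O (3 equiv), BF3·OEt2 (excess), 50–60 °C; then MeOH/H2O, 50 °C
Reagents that add atoms: butyric anhydride (13), CCCC(=O)OC(=O)CCC
Why: Friedel–Crafts-type C-acylation by the acylium equivalent formed from the anhydride and BF3, which should acylate the two most nucleophilic carbons (the remaining enol carbon C1 of ring A and the single free position of ring B, ortho to one methoxy group and para to the other), any enol ester formed first on ring A rearranging to the C-acyl triketone held as a difluoroboron chelate until the aqueous methanol work-up, while the methyl-capped phenols cannot enter cyclodehydration or quinone methide pathways.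

**Step 8**
Reactants: 14 2-butanoyl-6-[(5-butanoyl-2,4-dimethoxy-3,6-dimethylphenyl)methyl]-3,5-dihydroxy-4,4-dimethylcyclohexa-2,5-dien-1-one
Product: 15 2-butanoyl-6-[(5-butanoyl-2,4-dihydroxy-3,6-dimethylphenyl)methyl]-3,5-dihydroxy-4,4-dimethylcyclohexa-2,5-dien-1-one (CNP0295128.0)
Conditions: BBr3 (5 equiv), CH2Cl2, −78 °C to 0 °C; then ice-water
Reagents that add atoms: none
Why: Lewis acid ether cleavage, in which BBr3 coordinates each methoxy oxygen and bromide removes the methyl group by SN2, the aryl borates and boron chelates being hydrolysed on quenching, while the ketones and the acylated triketone should survive at low temperature.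

**Compound list**
1 | 2,5-dimethylresorcinol | Cc1cc(O)c(C)c(O)c1 | starting material
2 | 1,3-dimethoxy-2,5-dimethylbenzene | COc1cc(C)cc(OC)c1C | intermediate
3 | N-[(2,4-dimethoxy-3,6-dimethylphenyl)methylidene]-N-methylmethanaminium chloride (written as the chloride) | C[N+](C)=Cc1c(C)cc(OC)c(C)c1OC.[Cl-] | intermediate
4 | 2,4-dimethoxy-3,6-dimethylbenzaldehyde | O=Cc1c(C)cc(OC)c(C)c1OC | intermediate
5 | 3,3-dimethylpentane-2,4-dione | CC(=O)C(C)(C)C(C)=O | starting material
6 | 6-(2,4-dimethoxy-3,6-dimethylphenyl)-6-hydroxy-3,3-dimethylhexane-2,4-dione (racemic) | CC(=O)C(C)(C)C(=O)CC(O)c1c(C)cc(OC)c(C)c1OC | intermediate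
7 | 1-(2,4-dimethoxy-3,6-dimethylphenyl)-4,4-dimethyl-3,5-dioxohexyl methanesulfonate (racemic) | CC(=O)C(C)(C)C(=O)CC(OS(C)(=O)=O)c1c(C)cc(OC)c(C)c1OC | intermediate
8 | (E)-6-(2,4-dimethoxy-3,6-dimethylphenyl)-3,3-dimethylhex-5-ene-2,4-dione | CC(=O)C(C)(C)C(=O)/C=C/c1c(C)cc(OC)c(C)c1OC | intermediate
9 | 6-(2,4-dimethoxy-3,6-dimethylphenyl)-3,3-dimethylhexane-2,4-dione | CC(=O)C(C)(C)C(=O)CCc1c(C)cc(OC)c(C)c1OC | intermediate
10 | dimethyl carbonate | COC(=O)OC | starting material
11 | methyl 7-(2,4-dimethoxy-3,6-dimethylphenyl)-4,4-dimethyl-3,5-dioxoheptanoate | COC(=O)CC(=O)C(C)(C)C(=O)CCc1c(C)cc(OC)c(C)c1OC | intermediate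
12 | 2-[(2,4-dimethoxy-3,6-dimethylphenyl)methyl]-3,5-dihydroxy-4,4-dimethylcyclohexa-2,5-dien-1-one | O=C1C=C(O)C(C)(C)C(O)=C1Cc1c(C)cc(OC)c(C)c1OC | intermediate
13 | butyric anhydride | CCCC(=O)OC(=O)CCC | starting material
14 | 2-butanoyl-6-[(5-butanoyl-2,4-dimethoxy-3,6-dimethylphenyl)methyl]-3,5-dihydroxy-4,4-dimethylcyclohexa-2,5-dien-1-one | CCCC(=O)C1=C(O)C(C)(C)C(O)=C(Cc2c(C)c(C(=O)CCC)c(OC)c(C)c2OC)C1=O | intermediate
15 | 2-butanoyl-6-[(5-butanoyl-2,4-dihydroxy-3,6-dimethylphenyl)methyl]-3,5-dihydroxy-4,4-dimethylcyclohexa-2,5-dien-1-one | CCCC(=O)C1=C(O)C(C)(C)C(O)=C(Cc2c(C)c(C(=O)CCC)c(O)c(C)c2O)C1=O | target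

**Count and risks**
Total step count: 8. Longest linear sequence: 8 steps (1 to 15).

Steps most likely to fail:

Step 7. The acylation of ring B may stall, because the free position is flanked by methyl and methoxy and no free phenol is there to steer a Fries pathway. Under the hot Lewis acid the bond between the bridge CH2 and ring A may also ionise, with loss of the electron-rich benzyl group, or the ethers may be partly cleaved. The fallback sets out from 12 and reverses the order of events. BBr3 in CH2Cl2 would first free both phenols to give 2-[(2,4-dihydroxy-3,6-dimethylphenyl)methyl]-3,5-dihydroxy-4,4-dimethylcyclohexa-2,5-dien-1-one F1. The free resorcinol would then be acylated by O-butanoylation and Fries rearrangement with 13 and BF3·OEt2 at the lowest temperature that works, ring A being C-acylated in the same operation. This comes back to the route at 15.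

Step 6. Ring closure may fail because the ester is masked as the C2 enolate and is then a poor electrophile. The chain could instead fragment by retro-Claisen cleavage or stop at an enol lactone. The fallback sets out from aldehyde 4 and gives up the ring closure in favour of a known reductive alkylation of a cyclic 1,3-dione. Filicinic acid F2 (a known compound, used in excess to hold the reaction at mono-alkylation) would be condensed with 4 under L-proline catalysis (Knoevenagel condensation). This gives 2-[(2,4-dimethoxy-3,6-dimethylphenyl)methylidene]-5-hydroxy-6,6-dimethylcyclohex-4-ene-1,3-dione F3, which is reduced in the same flask by diethyl 2,6-dimethyl-1,4-dihydropyridine-3,5-dicarboxylate (Hantzsch ester) through conjugate transfer hydrogenation. The route is rejoined at 12.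

Step 3. The lithium aldolate may transfer an acyl group to its own oxygen (intramolecular retro-Claisen cleavage of the 1,3-diketone through a six-membered hemiketal) or revert by retro-aldol reaction. During the elimination the enone may also cyclise by intramolecular Michael addition of the methyl ketone. The fallback sets out from 4 and makes the same C–C bond by alkylation instead of condensation. NaBH4 in MeOH would give (2,4-dimethoxy-3,6-dimethylphenyl)methanol F4. Concentrated HCl would convert it into 2,4-dimethoxy-3,6-dimethylbenzyl chloride F5, used at once. SN2 alkylation of the lithium enolate of 5 (LiN(iPr)2, THF, −78 to 0 °C, enolate in excess to limit double alkylation) should then give 9 directly. The route is rejoined at 9 and step 4 is skipped.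

**Further compounds**
F1 | step 7 | 2-[(2,4-dihydroxy-3,6-dimethylphenyl)methyl]-3,5-dihydroxy-4,4-dimethylcyclohexa-2,5-dien-1-one | O=C1C=C(O)C(C)(C)C(O)=C1Cc1c(C)cc(O)c(C)c1O
F2 | step 6 | filicinic acid (3,5-dihydroxy-4,4-dimethylcyclohexa-2,5-dien-1-one) | O=C1C=C(O)C(C)(C)C(O)=C1
F3 | step 6 | 2-[(2,4-dimethoxy-3,6-dimethylphenyl)methylidene]-5-hydroxy-6,6-dimethylcyclohex-4-ene-1,3-dione (transient, alkene geometry not defined) | COc1cc(C)c(C=C2C(=O)C=C(O)C(C)(C)C2=O)c(OC)c1C
F4 | step 3 | (2,4-dimethoxy-3,6-dimethylphenyl)methanol | OCc1c(C)cc(OC)c(C)c1OC
F5 | step 3 | 2,4-dimethoxy-3,6-dimethylbenzyl chloride | ClCc1c(C)cc(OC)c(C)c1OC
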